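Ring C, the cyclohexane that carries both quaternary methyl carbons, is trans-fused to the gem-dimethylcyclohexane ring D. The CH2–CH2 bond of ring C and the C/D fusion bond (angular C–CH3 carbon to the fusion CH) flank one two-carbon unit, which is the retron of a [4+2] cycloaddition. An acyclic 2-methylidene trienal, whose formyl group is the latent angular methyl, is therefore folded by a catalytic enantioselective intramolecular Diels–Alder reaction that closes rings C and D at once and sets both fusion stereocentres. A ketene [2+2]/ring-opening sequence then installs the second quaternary methyl; ring A is attached by anti-selective allylation and the cyclooctene is closed by McMurry coupling.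

Key step: step 7

Remark: the (R)-configured oxazaborolidinium catalyst is assumed to give the drawn enantiomer of 10; if the opposite sense of induction were found, the (S)-catalyst would be used instead.

Step 1
Reactants: 1 3-chloro-2-(chloromethyl)prop-1-ene
Product: 2 benzyl 2-(chloromethyl)prop-2-en-1-yl ether
Conditions: BnOH, NaH, THF, 0 °C → rt (1 in threefold excess)
Reagents that add atoms: benzyl alcohol, OCc1ccccc1
Why: Williamson etherification of an allylic chloride, the excess of dichloride should hold substitution at one end.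

Step 2
Reactants: 2 benzyl 2-(chloromethyl)prop-2-en-1-yl ether
Product: 3 diethyl {2-[(benzyloxy)methyl]prop-2-en-1-yl}phosphonate
Conditions: P(OEt)3, neat, 140 °C
Reagents that add atoms: triethyl phosphite, CCOP(OCC)OCC
Why: Michaelis–Arbuzov reaction of a reactive allylic chloride.

Step 3
Reactants: 4 methyl 3,3-dimethylpent-4-enoate
Product: 6 methyl 7,7-diethoxy-3,3-dimethyl-6-methylideneheptanoate, via alkylborane 5 (not isolated)
Conditions: 9-BBN, THF, 0 °C → rt; then 2-bromo-3,3-diethoxyprop-1-ene, Pd(dppf)Cl2 (5 mol %), K3PO4, DMF/H2O, 50 °C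
Reagents that add atoms: 2-bromo-3,3-diethoxyprop-1-ene, C=C(Br)C(OCC)OCC
Why: anti-Markovnikov hydroboration of the only alkene followed by B-alkyl Suzuki–Miyaura coupling with a 1,1-disubstituted vinyl bromide, the ester being inert to both.

Step 4
Reactants: 6 methyl 7,7-diethoxy-3,3-dimethyl-6-methylideneheptanoate
Product: 7 7,7-diethoxy-3,3-dimethyl-6-methylideneheptanal
Conditions: i-Bu2AlH, CH2Cl2, −78 °C; aq. potassium sodium tartrate
Reagents that add atoms: none
Why: partial reduction of a methyl ester to the aldehyde through the stable tetrahedral aluminium hemiacetal at low temperature.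

Step 5
Reactants: 7 7,7-diethoxy-3,3-dimethyl-6-methylideneheptanal; 3 diethyl {2-[(benzyloxy)methyl]prop-2-en-1-yl}phosphonate
Product: 8 (7E)-9-[(benzyloxy)methyl]-1,1-diethoxy-5,5-dimethyl-2-methylidenedeca-7,9-diene
Conditions: 3, n-BuLi, THF, −78 °C; then 7, HMPA, −78 °C → rt
Reagents that add atoms: none
Why: Horner–Wadsworth–Emmons olefination with a lithiated allylic phosphonate, which should give the (E)-configured 1,3-diene.

Step 6
Reactants: 8 (7E)-9-[(benzyloxy)methyl]-1,1-diethoxy-5,5-dimethyl-2-methylidenedeca-7,9-diene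
Product: 9 (7E)-9-[(benzyloxy)methyl]-5,5-dimethyl-2-methylidenedeca-7,9-dienal
Conditions: 10% aq. oxalic acid, SiO2, CH2Cl2, rt; used at once
Reagents that add atoms: water, O
Why: mild acid hydrolysis of the acetal releases the 2-alkylacrolein without touching the diene or the benzyl ether.

Step 7
Reactants: 9 (7E)-9-[(benzyloxy)methyl]-5,5-dimethyl-2-methylidenedeca-7,9-dienal
Product: 10 7-[(benzyloxy)methyl]-2,2-dimethyl-1,2,3,4,4a,5,6,8a-octahydronaphthalene-4a-carbaldehyde (trans-fused, angular CHO and fusion H on opposite faces)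
Conditions: (R)-3,3-diphenyl-1-(o-tolyl)tetrahydro-1H,3H-pyrrolo[1,2-c][1,3,2]oxazaborole (20 mol %), HNTf2 (17 mol %), CH2Cl2, −78 → −40 °C
Reagents that add atoms: none
Why: Coordination of the formyl group to the chiral boron Lewis acid lowers the LUMO of the 2-alkylacrolein, which adds to the tethered (E)-diene in a concerted, asynchronous [4+2] cycloaddition; the closest known types are the oxazaborolidinium-catalysed enantioselective Diels–Alder reaction of 2-substituted acroleins and the intramolecular Diels–Alder reaction of 1,7,9-decatrienes. Ring C is closed by the cycloaddition itself as a cyclohexene, and ring D is closed in the same event in the fused mode, because the four-carbon tether joins the diene terminus to the internal dienophile carbon. The relative configuration (angular formyl trans to the fusion hydrogen, hence a trans-decalin) should follow from the formyl-endo, tether-exo chair-like transition state of the (E)-diene, and the absolute configuration of the quaternary carbon from shielding of one face of the coordinated s-trans enal by the aryl groups of the catalyst. Regiochemistry is enforced by the tether and matched by polarity, the nucleophilic CH2 terminus of the diene bonding to the enal β-carbon. The step needs endo (trans-fusion) and enantiofacial selectivity; the gem-dialkyl effect of the tether and the low uncatalysed rate of an α-alkylacrolein at −78 °C should let the catalysed pathway dominate.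

Step 8
Reactants: 10 7-[(benzyloxy)methyl]-2,2-dimethyl-1,2,3,4,4a,5,6,8a-octahydronaphthalene-4a-carbaldehyde
Product: 12 7-[(benzyloxy)methyl]-2,2,4a-trimethyl-1,2,3,4,4a,5,6,8a-octahydronaphthalene (trans-fused), via hydrazone 11 (not isolated)
Conditions: N2H4·H2O, KOH, diethylene glycol, 130 → 200 °C
Reagents that add atoms: none
Why: Wolff–Kishner reduction turns the neopentyl angular aldehyde into the angular methyl group without touching the stereocentres.

Step 9
Reactants: 12 7-[(benzyloxy)methyl]-2,2,4a-trimethyl-1,2,3,4,4a,5,6,8a-octahydronaphthalene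
Product: 13 cis-fused 2,2-dichlorocyclobutanone on the former C=C of 12 (CCl2 on the carbon bearing CH2OBn, C=O on the former vinylic CH, four-membered ring on the face opposite the angular methyl)
Conditions: Cl3CCOCl, Zn–Cu couple, POCl3, Et2O, rt
Reagents that add atoms: trichloroacetyl chloride, O=C(Cl)C(Cl)(Cl)Cl
Why: ketene–alkene [2+2] cycloaddition in which the carbonyl carbon bonds to the less substituted alkene carbon and both new bonds form suprafacially on the face away from the 1,3-related axial methyl, which sets the quaternary carbon and its neighbour.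

Step 10
Reactants: 13 dichlorocyclobutanone
Product: 14 methyl 2-[(benzyloxy)methyl]-2-(dichloromethyl)-4a,7,7-trimethyldecahydronaphthalene-1-carboxylate
Conditions: NaOMe, MeOH, 0 °C → rt
Reagents that add atoms: methanol, CO
Why: haloform-type ring opening of the strained α,α-dichloroketone (methoxide adds to the carbonyl, the dichloromethyl carbanion leaves), and the ester-bearing centre, which is epimerisable, should rest in the equatorial configuration already formed.

Step 11
Reactants: 14 dichloromethyl ester
Product: 15 methyl 2-[(benzyloxy)methyl]-2,4a,7,7-tetramethyldecahydronaphthalene-1-carboxylate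
Conditions: Bu3SnH (3 equiv), AIBN (cat.), toluene, 110 °C
Reagents that add atoms: none
Why: radical chain dehalogenation reduces the gem-dichloride to the second quaternary methyl group.

Step 12
Reactants: 15 methyl ester
Product: 16 2-[(benzyloxy)methyl]-2,4a,7,7-tetramethyldecahydronaphthalene-1-carbaldehyde
Conditions: i-Bu2AlH, toluene, −78 °C; aq. potassium sodium tartrate
Reagents that add atoms: none
Why: partial reduction of a hindered ester to the aldehyde, whose α-centre keeps the stable equatorial configuration.

Step 13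
Reactants: 16 aldehyde
Product: 17 (3E)-4-{2-[(benzyloxy)methyl]-2,4a,7,7-tetramethyldecahydronaphthalen-1-yl}but-3-en-2-one
Conditions: Ph3P=CHC(O)CH3, toluene, 100 °C
Reagents that add atoms: 1-(triphenyl-λ5-phosphanylidene)propan-2-one, CC(=O)C=P(c1ccccc1)(c1ccccc1)c1ccccc1
Why: Wittig olefination with a stabilised ylide gives the (E)-enone and brings in the last three carbons of the eight-membered ring.

Step 14
Reactants: 17 enone
Product: 18 4-[2-(hydroxymethyl)-2,4a,7,7-tetramethyldecahydronaphthalen-1-yl]butan-2-one
Conditions: H2 (1 atm), Pd/C, EtOAc/EtOH, rt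
Reagents that add atoms: none
Why: one catalytic hydrogenation saturates the conjugated alkene and cleaves the benzyl ether by hydrogenolysis, the ketone staying intact.

Step 15
Reactants: 18 hydroxy ketone
Product: 19 2,4a,7,7-tetramethyl-1-(3-oxobutyl)decahydronaphthalene-2-carbaldehyde
Conditions: DMP, NaHCO3, CH2Cl2, 0 °C → rt
Reagents that add atoms: none
Why: buffered hypervalent-iodine oxidation of the neopentyl primary alcohol gives the non-enolisable aldehyde under neutral conditions that should avoid intramolecular aldol reaction.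

Step 16
Reactants: 20 (4S)-4-hydroxycyclopent-2-en-1-one
Product: 21 (4S)-4-[(triethylsilyl)oxy]cyclopent-2-en-1-one
Conditions: Et3SiCl, imidazole, CH2Cl2, 0 °C
Reagents that add atoms: chlorotriethylsilane, CC[Si](Cl)(CC)CC
Why: silylation of the secondary alcohol with a group that can later be removed in the presence of tert-butyldimethylsilyl ethers.

Step 17
Reactants: 21 (4S)-4-[(triethylsilyl)oxy]cyclopent-2-en-1-one
Product: 22 (4S)-2-(hydroxymethyl)-4-[(triethylsilyl)oxy]cyclopent-2-en-1-one
Conditions: aq. HCHO, imidazole (cat.), THF/H2O, rt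
Reagents that add atoms: formaldehyde, C=O
Why: Morita–Baylis–Hillman hydroxymethylation at the α-carbon of the enone, which supplies the future ring A methyl carbon.

Step 18
Reactants: 22 hydroxymethyl enone
Product: 23 (1R,4S)-2-(hydroxymethyl)-4-[(triethylsilyl)oxy]cyclopent-2-en-1-ol
Conditions: NaBH4, CeCl3·7H2O, MeOH, −78 °C
Reagents that add atoms: none
Why: Luche 1,2-reduction in which hydride should add to the face opposite the silyloxy group, giving the cis-1,4-dioxygenated cyclopentene.

Step 19
Reactants: 23 diol
Product: 24 (1R,4S)-2-(bromomethyl)-4-[(triethylsilyl)oxy]cyclopent-2-en-1-ol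
Conditions: CBr4, PPh3, CH2Cl2, −40 → −10 °C
Reagents that add atoms: tetrabromomethane, BrC(Br)(Br)Br
Why: Appel bromination, which should take the primary allylic alcohol well before the secondary one at low temperature.

Step 20
Reactants: 24 bromo alcohol
Product: 25 tert-butyl{[(1R,4S)-2-(bromomethyl)-4-[(triethylsilyl)oxy]cyclopent-2-en-1-yl]oxy}dimethylsilane
Conditions: TBSOTf, 2,6-lutidine, CH2Cl2, −78 °C
Reagents that add atoms: tert-butyldimethylsilyl trifluoromethanesulfonate, CC(C)(C)[Si](C)(C)OS(=O)(=O)C(F)(F)F
Why: silylation of the remaining secondary alcohol with a non-nucleophilic base that leaves the allylic bromide alone.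

Step 21
Reactants: 19 keto aldehyde; 25 allylic bromide
Product: 27 4-{2-[hydroxy(2-methylidene-3-[(tert-butyldimethylsilyl)oxy]-5-[(triethylsilyl)oxy]cyclopentyl)methyl]-2,4a,7,7-tetramethyldecahydronaphthalen-1-yl}butan-2-one (anti carbinol, side chain trans to both silyloxy groups), via allylchromium dichloride 26 (not isolated)
Conditions: CrCl2 (4 equiv), THF, 0 °C → rt
Reagents that add atoms: none
Why: Nozaki–Hiyama–Kishi allylation, aldehyde-selective over the ketone, in which the allylchromium reagent should react through its ring γ-carbon in a closed chair transition state (anti carbinol) on the ring face opposite the adjacent triethylsilyloxy group, setting both new stereocentres and leaving an exocyclic methylene.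

Step 22
Reactants: 27 homoallylic alcohol
Product: 28 tert-butyldimethylsilyl ether of 27
Conditions: TBSOTf, 2,6-lutidine, CH2Cl2, −78 → 0 °C
Reagents that add atoms: tert-butyldimethylsilyl trifluoromethanesulfonate, CC(C)(C)[Si](C)(C)OS(=O)(=O)C(F)(F)F
Why: the reactive silyl triflate protects the hindered carbinol so that it cannot direct the later hydrogenation.

Step 23
Reactants: 28 tris(silyl) ether
Product: 29 cyclopentanol with the triethylsilyl group removed (exocyclic methylene retained)
Conditions: AcOH/THF/H2O (3:1:1), rt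
Reagents that add atoms: none
Why: selective acid hydrolysis of the more labile triethylsilyl ether frees the hydroxyl group that is homoallylic to the methylene group.

Step 24
Reactants: 29 homoallylic cyclopentanol
Product: 30 2-methylcyclopentanol (new methyl cis to the carbinol side chain, trans to the neighbouring silyloxy group)
Conditions: H2 (1 atm), [Ir(cod)(PCy3)(py)]PF6 (10 mol %), CH2Cl2, rt
Reagents that add atoms: none
Why: hydroxyl-directed hydrogenation in which the cationic iridium catalyst binds the free ring hydroxyl and should deliver hydrogen to the exocyclic methylene from that face, which sets the methyl-bearing centre.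

Step 25
Reactants: 30 cyclopentanol
Product: 31 diketone (cyclopentanone and methyl ketone, both other oxygens as tert-butyldimethylsilyl ethers)
Conditions: DMP, NaHCO3, CH2Cl2, rt
Reagents that add atoms: none
Why: neutral oxidation of the secondary alcohol, chosen to spare the α-stereocentre and the β-silyloxy group of the new ketone.

Step 26
Reactants: 31 diketone
Product: 32 bis(tert-butyldimethylsilyl) ether of the target
Conditions: TiCl3(DME)1.5, Zn–Cu couple, DME, reflux; 31 added by syringe pump (high dilution)
Reagents that add atoms: none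
Why: intramolecular McMurry coupling of the two ketones on low-valent titanium closes the eight-membered ring and places the tetrasubstituted alkene without ambiguity, the ring fixing its geometry.

Step 27
Reactants: 32 bis(silyl) ether
Product: 33 target diol CNP0213887.1
Conditions: Bu4NF, THF, 50 °C
Reagents that add atoms: none
Why: fluoride-mediated cleavage of both silyl ethers, which touches neither the alkene nor any stereocentre.

Compound list

1 | 3-chloro-2-(chloromethyl)prop-1-ene | C=C(CCl)CCl | starting material
2 | benzyl 2-(chloromethyl)prop-2-en-1-yl ether | C=C(CCl)COCc1ccccc1 | intermediate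
3 | diethyl {2-[(benzyloxy)methyl]prop-2-en-1-yl}phosphonate | C=C(COCc1ccccc1)CP(=O)(OCC)OCC | intermediate
4 | methyl 3,3-dimethylpent-4-enoate | C=CC(C)(C)CC(=O)OC | starting material
5 | methyl 5-(9-borabicyclo[3.3.1]nonan-9-yl)-3,3-dimethylpentanoate (alkylborane) | COC(=O)CC(C)(C)CCB1C2CCCC1CCC2 | intermediate
6 | methyl 7,7-diethoxy-3,3-dimethyl-6-methylideneheptanoate | C=C(C(OCC)OCC)CCC(C)(C)CC(=O)OC | intermediate
7 | 7,7-diethoxy-3,3-dimethyl-6-methylideneheptanal | C=C(C(OCC)OCC)CCC(C)(C)CC=O | intermediate
8 | (7E)-9-[(benzyloxy)methyl]-1,1-diethoxy-5,5-dimethyl-2-methylidenedeca-7,9-diene | C=C(C(OCC)OCC)CCC(C)(C)C/C=C/C(=C)COCc1ccccc1 | intermediate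
9 | (7E)-9-[(benzyloxy)methyl]-5,5-dimethyl-2-methylidenedeca-7,9-dienal | C=C(C=O)CCC(C)(C)C/C=C/C(=C)COCc1ccccc1 | intermediate
10 | 7-[(benzyloxy)methyl]-2,2-dimethyl-1,2,3,4,4a,5,6,8a-octahydronaphthalene-4a-carbaldehyde, trans-fused | C1=C(COCc3ccccc3)CC[C@]2(C=O)CCC(C)(C)C[C@@H]12 | intermediate
11 | hydrazone of 10 | C1=C(COCc3ccccc3)CC[C@]2(C=NN)CCC(C)(C)C[C@@H]12 | intermediate
12 | 7-[(benzyloxy)methyl]-2,2,4a-trimethyl-1,2,3,4,4a,5,6,8a-octahydronaphthalene, trans-fused | C1=C(COCc3ccccc3)CC[C@]2(C)CCC(C)(C)C[C@@H]12 | intermediate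
13 | cis-fused 2,2-dichlorocyclobutanone on ring C (CCl2 on the carbon bearing CH2OBn, four-membered ring anti to the angular methyl) | c1ccccc1COC[C@@]2(C(Cl)(Cl)C4=O)CC[C@]3(C)CCC(C)(C)C[C@H]3[C@@H]24 | intermediate
14 | methyl 2-[(benzyloxy)methyl]-2-(dichloromethyl)-4a,7,7-trimethyldecahydronaphthalene-1-carboxylate | c1ccccc1COC[C@@]2(C(Cl)Cl)CC[C@]3(C)CCC(C)(C)C[C@H]3[C@@H]2C(=O)OC | intermediate
15 | methyl 2-[(benzyloxy)methyl]-2,4a,7,7-tetramethyldecahydronaphthalene-1-carboxylate | c1ccccc1COC[C@@]2(C)CC[C@]3(C)CCC(C)(C)C[C@H]3[C@@H]2C(=O)OC | intermediate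
16 | 2-[(benzyloxy)methyl]-2,4a,7,7-tetramethyldecahydronaphthalene-1-carbaldehyde | c1ccccc1COC[C@@]2(C)CC[C@]3(C)CCC(C)(C)C[C@H]3[C@@H]2C=O | intermediate
17 | (3E)-4-{2-[(benzyloxy)methyl]-2,4a,7,7-tetramethyldecahydronaphthalen-1-yl}but-3-en-2-one | c1ccccc1COC[C@@]2(C)CC[C@]3(C)CCC(C)(C)C[C@H]3[C@@H]2/C=C/C(C)=O | intermediate
18 | 4-[2-(hydroxymethyl)-2,4a,7,7-tetramethyldecahydronaphthalen-1-yl]butan-2-one | OC[C@@]2(C)CC[C@]3(C)CCC(C)(C)C[C@H]3[C@@H]2CCC(C)=O | intermediate
19 | 2,4a,7,7-tetramethyl-1-(3-oxobutyl)decahydronaphthalene-2-carbaldehyde | O=C[C@@]2(C)CC[C@]3(C)CCC(C)(C)C[C@H]3[C@@H]2CCC(C)=O | intermediate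
20 | (4S)-4-hydroxycyclopent-2-en-1-one | O=C1C=C[C@@H](O)C1 | starting material
21 | (4S)-4-[(triethylsilyl)oxy]cyclopent-2-en-1-one | O=C1C=C[C@@H](O[Si](CC)(CC)CC)C1 | intermediate
22 | (4S)-2-(hydroxymethyl)-4-[(triethylsilyl)oxy]cyclopent-2-en-1-one | O=C1C(CO)=C[C@@H](O[Si](CC)(CC)CC)C1 | intermediate
23 | (1R,4S)-2-(hydroxymethyl)-4-[(triethylsilyl)oxy]cyclopent-2-en-1-ol | [C@H]1(O[Si](CC)(CC)CC)C[C@@H](O)C(CO)=C1 | intermediate
24 | (1R,4S)-2-(bromomethyl)-4-[(triethylsilyl)oxy]cyclopent-2-en-1-ol | [C@H]1(O[Si](CC)(CC)CC)C[C@@H](O)C(CBr)=C1 | intermediate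
25 | tert-butyl{[(1R,4S)-2-(bromomethyl)-4-[(triethylsilyl)oxy]cyclopent-2-en-1-yl]oxy}dimethylsilane | [C@H]1(O[Si](CC)(CC)CC)C[C@@H](O[Si](C)(C)C(C)(C)C)C(CBr)=C1 | intermediate
26 | allylchromium dichloride formed from 25 | [C@H]1(O[Si](CC)(CC)CC)C[C@@H](O[Si](C)(C)C(C)(C)C)C(C[Cr](Cl)Cl)=C1 | intermediate
27 | homoallylic alcohol from 19 and 25 (anti carbinol, exocyclic methylene on ring A) | [C@H]2(O[Si](CC)(CC)CC)C[C@@H](O[Si](C)(C)C(C)(C)C)C(=C)[C@@H]2[C@@H](O)[C@@]4(C)CC[C@]3(C)CCC(C)(C)C[C@H]3[C@@H]4CCC(C)=O | intermediate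
28 | tert-butyldimethylsilyl ether of 27 | [C@H]2(O[Si](CC)(CC)CC)C[C@@H](O[Si](C)(C)C(C)(C)C)C(=C)[C@@H]2[C@@H](O[Si](C)(C)C(C)(C)C)[C@@]4(C)CC[C@]3(C)CCC(C)(C)C[C@H]3[C@@H]4CCC(C)=O | intermediate
29 | cyclopentanol from 28 after removal of the triethylsilyl group | [C@H]2(O)C[C@@H](O[Si](C)(C)C(C)(C)C)C(=C)[C@@H]2[C@@H](O[Si](C)(C)C(C)(C)C)[C@@]4(C)CC[C@]3(C)CCC(C)(C)C[C@H]3[C@@H]4CCC(C)=O | intermediate
30 | 2-methylcyclopentanol from hydrogenation of 29 (methyl cis to the side chain) | [C@H]2(O)C[C@@H](O[Si](C)(C)C(C)(C)C)[C@H](C)[C@@H]2[C@@H](O[Si](C)(C)C(C)(C)C)[C@@]4(C)CC[C@]3(C)CCC(C)(C)C[C@H]3[C@@H]4CCC(C)=O | intermediate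
31 | diketone (cyclopentanone and methyl ketone) | O=C2C[C@@H](O[Si](C)(C)C(C)(C)C)[C@H](C)[C@@H]2[C@@H](O[Si](C)(C)C(C)(C)C)[C@@]4(C)CC[C@]3(C)CCC(C)(C)C[C@H]3[C@@H]4CCC(C)=O | intermediate
32 | bis(tert-butyldimethylsilyl) ether of the target | C/C1=C2\C[C@@H](O[Si](C)(C)C(C)(C)C)[C@H](C)[C@@H]2[C@@H](O[Si](C)(C)C(C)(C)C)[C@@]2(C)CC[C@]3(C)CCC(C)(C)C[C@H]3[C@@H]2CC1 | intermediate
33 | CNP0213887.1 (5-8-6-6 tetracyclic diol) | C/C1=C2\C[C@@H](O)[C@H](C)[C@@H]2[C@@H](O)[C@@]2(C)CC[C@]3(C)CCC(C)(C)C[C@H]3[C@@H]2CC1 | target

Total step count: 27 (steps 1–2 phosphonate, steps 3–15 rings C and D, steps 16–20 ring A, steps 21–27 coupling and endgame).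
Longest linear sequence: 20 steps, from 4 to 33 (steps 3–15 and 21–27).

Steps most likely to fail

Step 7. Enantiofacial control or endo (trans-fusion) selectivity may erode, or the enal may oligomerise under the strong Lewis acid. The fallback sets out from acetal 8 and returns at aldehyde 10. Transacetalisation of 8 with enantiopure anti-pentane-2,4-diol (pyridinium p-toluenesulfonate, benzene, reflux) would give the chiral dioxane acetal F1. Catalytic TMSOTf in CH2Cl2 at −78 °C would then open the acetal to an alkoxy-stabilised allyl cation, which should undergo an ionic intramolecular Diels–Alder reaction under control of the covalently bound diol to the cycloadduct acetal F2 (the enantiomer of the diol is chosen so that the drawn ring-fusion configuration is formed). Aqueous oxalic acid would hydrolyse F2 to 10.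

Step 26. Reductive coupling may stop at the pinacol stage or go intermolecular, the centre α to the cyclopentanone may epimerise, or the β-silyloxy group may be eliminated at reflux. The fallback sets out from diketone 31 and returns at 32. SmI2 in THF/HMPA at −78 °C → rt would effect an intramolecular pinacol coupling to the cis-diol F3. 1,1'-Thiocarbonyldiimidazole with DMAP in toluene at reflux would convert F3 into the cyclic thiocarbonate F4. Corey–Winter olefination of F4 with 1,3-dimethyl-2-phenyl-1,3,2-diazaphospholidine at 40 °C should then release the tetrasubstituted alkene 32 by stereospecific syn elimination.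

Step 21. The allylchromium species may undergo β-elimination of the neighbouring silyloxy group, its facial preference may be mismatched with the hindered α-quaternary aldehyde, or the keto aldehyde may undergo aldol side reactions. The fallback sets out from bromide 25 and returns at 27. Borylation of 25 with bis(pinacolato)diboron and Pd2(dba)3 in DMSO at 50 °C would give the primary allylboronate F5. Thermal allylboration of aldehyde 19 with F5 in toluene at rt should pass through a closed chair transition state with the same anti and facial preferences and leave the ketone untouched, giving 27 after aqueous work-up.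

Further compounds

F1 | step 7 | 2-[(7E)-9-(benzyloxymethyl)-5,5-dimethyldeca-1,7,9-trien-2-yl]-trans-4,6-dimethyl-1,3-dioxane (chiral acetal of 9; the SMILES of F1 and F2 omit the stereocentres of the diol) | C=C(C1OC(C)CC(C)O1)CCC(C)(C)C/C=C/C(=C)COCc1ccccc1
F2 | step 7 | trans-4,6-dimethyl-1,3-dioxane acetal of aldehyde 10 | C1=C(COCc3ccccc3)CC[C@]2(C4OC(C)CC(C)O4)CCC(C)(C)C[C@@H]12
F3 | step 26 | cis-1,2-diol from pinacol coupling of 31 (two new carbinol centres not assigned) | CC1(O)C2(O)C[C@@H](O[Si](C)(C)C(C)(C)C)[C@H](C)[C@@H]2[C@@H](O[Si](C)(C)C(C)(C)C)[C@@]4(C)CC[C@]3(C)CCC(C)(C)C[C@H]3[C@@H]4CC1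
F4 | step 26 | cyclic thiocarbonate of F3 | CC12OC(=S)OC23C[C@@H](O[Si](C)(C)C(C)(C)C)[C@H](C)[C@@H]3[C@@H](O[Si](C)(C)C(C)(C)C)[C@@]4(C)CC[C@]5(C)CCC(C)(C)C[C@H]5[C@@H]4CC1
F5 | step 21 | pinacol allylboronate from 25 | [C@H]1(O[Si](CC)(CC)CC)C[C@@H](O[Si](C)(C)C(C)(C)C)C(CB2OC(C)(C)C(C)(C)O2)=C1
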